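How fast does Sub fall in the teal run? The conditions and readings are these.

| setting | ochre | teal | flask |
|---|---|---|---|
| Sub | 0.090 M | 0.14 M | 0.18 M |
| Spx | 7.6 mM (held) | 7.6 mM (held) | 7.6 mM (held) |
| remark | run made earlier | run made earlier |  |
| time |  |  | 2.0 min |

| run | time / min | Sub.Spx2 / % | Sub / % |
|---|---|---|---|
| ochre | 0.167 | 6.6 | 90.8 |
| ochre | 0.333 | 13.0 | 80.4 |
| ochre | 0.667 | 23.5 | 60.3 |
| ochre | 1.00 | 33.1 | 36.7 |
| ochre | 1.33 | 41.5 | 17.4 |
| ochre | 2.00 | 47.8 | 0.2 |
| ochre | 2.50 | 39.0 | 0 |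
| teal | 0.167 | 4.5 | 93.7 |
| teal | 0.333 | 8.4 | 86.3 |
| teal | 0.667 | 14.2 | 70.1 |
| teal | 1.00 | 17.8 | 54.0 |
| teal | 1.33 | 22.6 | 37.7 |
| teal | 2.00 | 32.8 | 10.2 |
| teal | 2.50 | 35.5 | 0.6 |

(scatter of a reading: 0.5 percentage points)

- in percentages every species weighs as the Sub in it: one Sdp3 counts as two
- at the start none of Spx2 is dissolved
- the numbers in the tables scatter with a standard deviation of 0.5 percentage points
- on the list of suspects stand: Spx2 -> Sdp; Sub + Spx2 -> Sub.Spx2; Sub.Spx2 <-> Sdp4; Spx <-> Spx2; Spx2 + Sub.Spx2 -> Sdp2; Sub + Sub.Spx2 -> Sdp3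

- eta: doubling the transfer coefficient of Spx, all else as stated
- delta: doubling the saturation concentration of Spx, all else as stated

1. amount of Sub.Spx2 at 2.0 min, in percent of the Sub charged
2. the change that raises the amount of Sub.Spx2 at 2.0 min, in percent of the Sub charged most ("none" if none brings more than 2 percentage points) (eta / delta / none)
3. amount of Sub.Spx2 at 2.0 min, in percent of the Sub charged, after delta

On the straight stretch of the teal run, Sub goes from 70.1% at 0.667 min to 37.7% at 1.33 min, of a charge of 0.14 M, which is a rate r of 0.0684 M min⁻¹.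

And the ochre run, over the same stretch? It gives 0.0582 M min⁻¹. In logarithms, the slope of ln r against ln charge, read off these two runs as an apparent order in Sub, is n = 0.365, less than one, so between these two charges the rate moves weakly.

What carries over to the flask? Teal's rate gives the flask 2.63 min. That is its clearing time τ, the charge of Sub divided by the rate at which Sub falls.

Why does τ matter? In the ochre run, the highest Sub.Spx2 reading, 47.8%, stands where Sub reads 0.2%, and the next reading is 39.0%.

Where is the weak spot? The flask holds more Sub than the teal run, and n is not zero. Stretching r by n shortens τ to 2.40 min, still longer than 2.0 min. So I reckon on 16.7% to 24.0% of the Sub left at that time.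

The forecast gives 23% for the flask, “with Sub not yet consumed”, names eta as the better change and gives 32% after delta.

The flask gives 21.1%, with 22.1% of its Sub left. The better change is eta, which adds 13 percentage points, while delta adds 11 points and reaches 31.7%.

    Spx2 → Sdp (k = 0.00311 s⁻¹)
    Sub + Spx2 → Sub.Spx2 (k = 53.0 M⁻¹ s⁻¹)
    Sub.Spx2 ⇌ Sdp4 (K = 0.210, k = 0.00879 s⁻¹)
    Spx ⇌ Spx2, rate k4*(csat - [Spx2]) (kL = 0.105 s⁻¹)
    Spx2 + Sub.Spx2 → Sdp2 (k = 1.42 M⁻¹ s⁻¹)
    Sub + Sub.Spx2 → Sdp3 (k = 0.205 M⁻¹ s⁻¹)

At 2.00 min in the flask, the path to Sub.Spx2 uses Sub 2.4 times as fast as the path to Sdp3, and Sub.Spx2 is made 1.88 times as fast as it is used up, each step taken net. For the neighbour flask with 0.045 M of Sub, the ochre rate stretched by n gives an estimated τ of 0.995 min, shorter than 2.0 min. At 2.00 min that flask holds 0% of its Sub, with Sdp2 at 26.7% and Sub.Spx2 at 46.9%.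

The earlier runs and the new flask were generated by integration for an exercise; the scatter is artificial.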